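The numbers were chosen freely; the flask was simulated.

Every starting complex charged stays in the count: at any moment it stands as itself, as an exchanged complex, or as quenched substrate. The incoming ligand likewise stands free, dormant or bound in an exchanged complex.

all flasks: starting complex 0.10 M; incoming ligand 0.110 M; protic impurity 2.00 mM
- north-west: time 30 s
- south: time 40 s
- north: time 50 s

    starting complex + incoming ligand ⇌ leaving ligand + complex with one exchanged (K1 = 0.51, k1 = 0.18 L mol⁻¹ s⁻¹)
    protic impurity + starting complex → quenched substrate (k2 = 14 L mol⁻¹ s⁻¹)
    leaving ligand → by-product carried off (k3 = 0.033 s⁻¹)
    complex with one exchanged + incoming ligand ⇌ leaving ligand + complex with two exchanged (K4 = 2.5, k4 = 0.20 L mol⁻¹ s⁻¹)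
    complex with two exchanged + incoming ligand ⇌ leaving ligand + complex with three exchanged (K5 = 0.18, k5 = 0.18 L mol⁻¹ s⁻¹)
    incoming ligand ⇌ dormant form (K6 = 1.5, k6 = 0.16 s⁻¹)

* which of these there is most of at the end, counted by the starting complex in it, north-west (complex with two exchanged / complex with one exchanged / complex with three exchanged / starting complex)
* which of these there is most of at the end, counted by the starting complex in it, south (complex with two exchanged / complex with one exchanged / complex with three exchanged / starting complex)
* which of these there is most of at the end, counted by the starting complex in it, north (complex with two exchanged / complex with one exchanged / complex with three exchanged / starting complex)
* amount of the one of these that there is most of at the end, in percent of the starting complex charged, north-west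
* amount of the one of these that there is most of at the end, in percent of the starting complex charged, south
* amount of the one of these that there is most of at the end, in percent of the starting complex charged, north

The protic impurity acts first. Its half-life of 0.50 s is far shorter than the 35 s of starting complex by forward exchange at the north-west charges. So the reckoning lets it take a share 2.00 % of the charge, one starting complex for each protic impurity.

After that, by the forward exchange, the logarithm of [starting complex] falls at 0.18 L mol⁻¹ s⁻¹ times [incoming ligand], a pseudo-first-order decay that integrates in closed form. With [incoming ligand] held as charged, north would keep 36.4 %.

But the ligand does not stay free. Its relaxation with the dormant form has a half-life of 2.60 s, shorter than that exchange. So [incoming ligand] is reckoned from then on at the charge divided by one plus 1.5, which is 0.0440 M. That gives 0.00792 s⁻¹, the survival constant: 0.18 L mol⁻¹ s⁻¹ times the level of free incoming ligand. The share of starting complex left is then the part the impurity spared times the exponential of minus this constant times the time: 77.3 % in north-west, 71.4 % in south, 66.0 % in north.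

One objection is that the free level is not steady. The first seconds, with more ligand free, add 0.0445 to the north exponent of 0.396. The draining pool later subtracts 0.0577. Their net change to the exponent is 0.0132.

The harder objection is the back step. Leaving ligand has a half-life of 21.0 s against being carried off, shorter than the north time. So in north it is reckoned near 0.0158 M, where making by the first exchange equals removal. At that level, with every exchanged complex counted as complex with one exchanged, the back step returns 34.3 % of the forward flow at the end of north. Taken as growing evenly from zero, that share averages 17.1 %, which lifts the estimate for north to 70.6 %. The north-west and south values stand without this correction. Even the uncorrected north value exceeds the 32.0 % left for the exchanged complexes together, so starting complex is reckoned to lead in north, and the values for north-west and south are higher still.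

The forecast puts starting complex first in north-west at 77 %, starting complex in south at 74 % and starting complex in north at 71 %, since “the starting complex stays well ahead at all three times”.

The simulation gives starting complex at 78.0 % in north-west, starting complex at 74.4 % in south and starting complex at 71.3 % in north.

North has not come to rest. At ten times the time, starting complex in north stands at 39.2 %, down 32 percentage points, and complex with two exchanged has risen from 4.56 % to 24.7 %. The survival constant carried that far in north gives 1.87 %, well below the flask. Free incoming ligand in north by then is 3.90 % of its charge, against the 40.0 % the constant assumes.

The neighbour of north with 0.025 M of starting complex keeps the same survival constant, which contains no [starting complex], while the impurity's share grows to 8.00 %, so the reckoning gives 61.9 %. That neighbour flask ends with 61.2 % of its charged starting complex.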